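## Retrosynthetic overview
1. The tiglate (acylation at the C1' oxygen), the enal (allylic oxidation of a C2 isopropenyl group), the isopropenyl group (dehydration of a C2 CMe2OH group) and the C3 acetate all lead back to one silyl-protected 2,3-trans diol.
2. Feature used: the run C3a–C3(O)–C2(O1)–C(exocyclic) of the dihydrofuran ring. It equals the ortho carbon and the oxygen of a para-substituted phenol plus three carbons of (R)-3,3-dimethyloxirane-2-carbaldehyde: CHO becomes C3, the secondary epoxide carbon becomes C2, and CMe2 becomes the exocyclic carbon.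
3. Key disconnection: C3a–C3 (magnesium-templated ortho-hydroxyalkylation) and O1–C2 (epoxide opening by the phenoxide), both made in one flask.
4. Ring order: the benzene ring is bought, and the dihydrofuran ring is the only ring formed, in the key step.
5. Stereocentres: C1' by CBS reduction, C2 from a Sharpless epoxide (inverted on closure), C3 relayed from the epoxide by chelation.

Key step: step 7

Assumption: both coupling partners are used at the enantiomeric purity the catalytic steps deliver. The minor enantiomer of either partner ends in a diastereomer of the annulation product, which chromatography after the key step should remove.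

## Route

Step 1
Reactants: 1 4-hydroxyacetophenone
Product: 2 1-[4-(tert-butyldimethylsilyloxy)phenyl]ethanone
Conditions: TBSCl (1.1 equiv), imidazole (2 equiv), DMF, 0 °C → rt
Reagents that add atoms: tert-butyldimethylsilyl chloride, CC(C)(C)[Si](C)(C)Cl
Why: Imidazole-promoted O-silylation of the phenol, needed so that the acidic OH neither consumes borane nor binds the oxazaborolidine in step 2.

Step 2
Reactants: 2 1-[4-(tert-butyldimethylsilyloxy)phenyl]ethanone
Product: 3 (1R)-1-[4-(tert-butyldimethylsilyloxy)phenyl]ethanol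
Conditions: (S)-2-methyl-CBS-oxazaborolidine (10 mol %), BH3·SMe2 (0.7 equiv), THF, −20 °C, slow addition of 2; MeOH quench
Reagents that add atoms: none
Why: Corey–Bakshi–Shibata reduction, in which the (S)-oxazaborolidine–BH3 complex binds the ketone oxygen anti to the aryl group and passes hydride to the Si face, as for acetophenone itself, and so should set the (R)-carbinol centre C1'.

Step 3
Reactants: 3 (1R)-1-[4-(tert-butyldimethylsilyloxy)phenyl]ethanol
Product: 4 bis-TBS ether, tert-butyl{4-[(1R)-1-(tert-butyldimethylsilyloxy)ethyl]phenoxy}dimethylsilane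
Conditions: TBSCl (1.2 equiv), imidazole (2.5 equiv), DMF, rt
Reagents that add atoms: tert-butyldimethylsilyl chloride, CC(C)(C)[Si](C)(C)Cl
Why: Standard silylation of a secondary alcohol at oxygen, so the C1'–O bond and its configuration are untouched.

Step 4
Reactants: 4 bis-TBS ether
Product: 5 4-[(1R)-1-(tert-butyldimethylsilyloxy)ethyl]phenol
Conditions: Cs2CO3 (0.3 equiv), DMF–H2O (10:1), rt; pH 7 buffer work-up
Reagents that add atoms: none
Why: Chemoselective base-mediated desilylation, which works because phenoxide leaves silicon far more readily than a secondary alkoxide, so that only the aryl silyl ether is hydrolysed and the temperature stays too low for loss of silanolate through a para-quinone methide.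

Step 5
Reactants: 6 3-methylbut-2-en-1-ol (prenol)
Product: 7 [(2S)-3,3-dimethyloxiran-2-yl]methanol
Conditions: Ti(OiPr)4 (5 mol %), L-(+)-diisopropyl tartrate (6 mol %), t-BuOOH (1.5 equiv), 4 Å MS, CH2Cl2, −20 °C; non-aqueous work-up, distillation
Reagents that add atoms: tert-butyl hydroperoxide, CC(C)(C)OO
Why: Katsuki–Sharpless asymmetric epoxidation, in which the titanium–L-(+)-tartrate complex binds the allylic alkoxide and the peroxide and, by the empirical face rule of the reaction, gives the 2S epoxy alcohol.

Step 6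
Reactants: 7 [(2S)-3,3-dimethyloxiran-2-yl]methanol
Product: 8 (2R)-3,3-dimethyloxirane-2-carbaldehyde
Conditions: TEMPO (10 mol %), PhI(OAc)2 (1.1 equiv), CH2Cl2, 0 °C → rt; cold NaHCO3 wash, bulb-to-bulb distillation
Reagents that add atoms: none
Why: Oxoammonium (TEMPO/PhI(OAc)2) oxidation stops at the aldehyde and does not touch the epoxide carbon, whose descriptor turns from S to R only because CHO outranks CMe2.

Step 7
Reactants: 5 4-[(1R)-1-(tert-butyldimethylsilyloxy)ethyl]phenol, 8 (2R)-3,3-dimethyloxirane-2-carbaldehyde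
Product: 11 (2R,3R)-5-[(1R)-1-(tert-butyldimethylsilyloxy)ethyl]-2-(2-hydroxypropan-2-yl)-2,3-dihydrobenzofuran-3-ol (2,3-trans diol), via bromomagnesium phenoxide 9 (not isolated), via magnesium-bound syn epoxy alcohol 10 (not isolated)
Conditions: EtMgBr (1.0 equiv), Et2O, 0 °C; solvent exchange to CH2Cl2; 8 (1.2 equiv), −30 → 0 °C; then K2CO3 (2 equiv), MeOH, 0 → 30 °C, one pot
Reagents that add atoms: none
Why: Proposed new method: EtMgBr turns 5 into the phenoxide 9, whose magnesium in non-coordinating CH2Cl2 binds the carbonyl and the epoxide oxygen of 8, so that the ortho carbon attacks the aldehyde through a cyclic six-membered transition state and rearomatisation of the dienone gives 10 with the C3a–C3 bond in place. The closest known reaction types are the ortho-specific, syn-selective hydroxyalkylation of bromomagnesium phenoxides with chiral α-alkoxy aldehydes and the base-mediated cyclisation of ortho-(3,3-dimethyloxiranylmethyl)phenols to 2-(2-hydroxypropan-2-yl)dihydrobenzofurans; what has not been shown is an epoxy aldehyde as the electrophile and the merger of both events in one flask. The dihydrofuran ring closes in the 5-exo-tet mode, the phenoxide oxygen displacing the epoxide oxygen from the secondary carbon by SN2 once K2CO3/MeOH has taken the magnesium out as its carbonate. C3 is set by the epoxide stereocentre, because in the five-membered chelate the CMe2 carbon shields one carbonyl face and attack past the epoxide C–H gives the syn (1R,2'S) epoxy alcohol; C2 is the Sharpless-derived carbon, inverted in the closure, and syn plus inversion equals 2,3-trans (2R,3R). Site selectivity is secured by the substrate, since the para position is blocked and the two ortho positions are equivalent, while low temperature and one equivalent of phenoxide hold back a second arylation through an ortho-quinone methide. The 5-exo over 6-endo preference rests on the basic medium freed of Lewis acid, in which the less hindered secondary carbon is attacked and no cationic character builds up at the CMe2 carbon.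

Step 8
Reactants: 11 2,3-trans diol
Product: 12 (2R,3R)-5-[(1R)-1-(tert-butyldimethylsilyloxy)ethyl]-2-(2-hydroxypropan-2-yl)-2,3-dihydrobenzofuran-3-yl acetate
Conditions: Ac2O (1.2 equiv), pyridine (3 equiv), DMAP (5 mol %), CH2Cl2, 0 °C
Reagents that add atoms: acetic anhydride, CC(=O)OC(C)=O
Why: Chemoselective acylation under DMAP catalysis, the secondary C3 alcohol reacting much faster than the hindered tertiary one and with retention because only the O–H bond is broken.

Step 9
Reactants: 12 hydroxy acetate
Product: 13 (2S,3R)-5-[(1R)-1-(tert-butyldimethylsilyloxy)ethyl]-2-(prop-1-en-2-yl)-2,3-dihydrobenzofuran-3-yl acetate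
Conditions: Burgess reagent (2 equiv), toluene, 50 °C
Reagents that add atoms: none
Why: Burgess dehydration, a syn (Ei) elimination of the tertiary sulfamate that should take one of the six methyl hydrogens in preference to the single, hindered and O1-deactivated C2–H, under neutral conditions that spare the C3 acetate and the silyl ether (the C2 descriptor turns to S by priority change only).

Step 10
Reactants: 13 isopropenyl acetate
Product: 14 (2S,3R)-5-[(1R)-1-(tert-butyldimethylsilyloxy)ethyl]-2-(3-hydroxyprop-1-en-2-yl)-2,3-dihydrobenzofuran-3-yl acetate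
Conditions: SeO2 (0.3 equiv), t-BuOOH (2.5 equiv, in decane), CH2Cl2, 0 °C → rt
Reagents that add atoms: selenium dioxide, O=[Se]=O; tert-butyl hydroperoxide, CC(C)(C)OO
Why: SeO2-catalysed allylic hydroxylation (Riley-type oxidation, ene reaction followed by [2,3]-sigmatropic shift), which on a 1,1-disubstituted alkene prefers a methyl over a methine hydrogen and has precedent on the isopropenyl groups of terpenoids and rotenoids.

Step 11
Reactants: 14 allylic alcohol
Product: 15 (2S,3R)-5-[(1R)-1-(tert-butyldimethylsilyloxy)ethyl]-2-(3-oxoprop-1-en-2-yl)-2,3-dihydrobenzofuran-3-yl acetate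
Conditions: activated MnO2 (15 equiv), CH2Cl2, rt
Reagents that add atoms: none
Why: MnO2 oxidises only the allylic alcohol, brings any enal already formed in step 10 along unchanged and is neutral enough for the acetate and the silyl ether.

Step 12
Reactants: 15 silyl-protected enal
Product: 16 (2S,3R)-5-[(1R)-1-hydroxyethyl]-2-(3-oxoprop-1-en-2-yl)-2,3-dihydrobenzofuran-3-yl acetate
Conditions: n-Bu4NF (2 equiv), AcOH (2 equiv), THF, 0 °C → rt
Reagents that add atoms: none
Why: Fluoride-induced desilylation buffered with AcOH, which attacks silicon only, so that C1' keeps its configuration, and keeps the medium near neutral so that the enal and the acetate should survive.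

Step 13
Reactants: 16 benzylic alcohol, 17 tiglic acid [(E)-2-methylbut-2-enoic acid]
Product: 18 (1R)-1-[(2S,3R)-3-acetoxy-2-(3-oxoprop-1-en-2-yl)-2,3-dihydrobenzofuran-5-yl]ethyl (E)-2-methylbut-2-enoate (CNP0294391.1)
Conditions: 17 (1.5 equiv), DCC (1.5 equiv), DMAP (0.2 equiv), CH2Cl2, 0 °C → rt
Reagents that add atoms: none
Why: Steglich esterification, in which the alcohol oxygen attacks the acylpyridinium ion so that C1' is retained, and tiglic acid, being the stable E isomer, has no drive to isomerise.

## Compound list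
1 | 4-hydroxyacetophenone | CC(=O)c1ccc(O)cc1 | starting material
2 | 1-[4-(tert-butyldimethylsilyloxy)phenyl]ethanone | CC(=O)c1ccc(O[Si](C)(C)C(C)(C)C)cc1 | intermediate
3 | (1R)-1-[4-(tert-butyldimethylsilyloxy)phenyl]ethanol | C[C@@H](O)c1ccc(O[Si](C)(C)C(C)(C)C)cc1 | intermediate
4 | tert-butyl{4-[(1R)-1-(tert-butyldimethylsilyloxy)ethyl]phenoxy}dimethylsilane | C[C@@H](O[Si](C)(C)C(C)(C)C)c1ccc(O[Si](C)(C)C(C)(C)C)cc1 | intermediate
5 | 4-[(1R)-1-(tert-butyldimethylsilyloxy)ethyl]phenol | C[C@@H](O[Si](C)(C)C(C)(C)C)c1ccc(O)cc1 | intermediate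
6 | 3-methylbut-2-en-1-ol | CC(C)=CCO | starting material
7 | [(2S)-3,3-dimethyloxiran-2-yl]methanol | OC[C@@H]1OC1(C)C | intermediate
8 | (2R)-3,3-dimethyloxirane-2-carbaldehyde | O=C[C@@H]1OC1(C)C | intermediate
9 | bromomagnesium 4-[(1R)-1-(tert-butyldimethylsilyloxy)ethyl]phenoxide | C[C@@H](O[Si](C)(C)C(C)(C)C)c1ccc(O[Mg]Br)cc1 | intermediate
10 | bromomagnesium 4-[(1R)-1-(tert-butyldimethylsilyloxy)ethyl]-2-{(R)-[(2S)-3,3-dimethyloxiran-2-yl](hydroxy)methyl}phenoxide (syn epoxy alcohol) | C[C@@H](O[Si](C)(C)C(C)(C)C)c1ccc(O[Mg]Br)c(c1)[C@@H](O)[C@@H]2OC2(C)C | intermediate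
11 | (2R,3R)-5-[(1R)-1-(tert-butyldimethylsilyloxy)ethyl]-2-(2-hydroxypropan-2-yl)-2,3-dihydrobenzofuran-3-ol | CC(C)(O)[C@@H]1Oc2ccc([C@@H](C)O[Si](C)(C)C(C)(C)C)cc2[C@H]1O | intermediate
12 | (2R,3R)-5-[(1R)-1-(tert-butyldimethylsilyloxy)ethyl]-2-(2-hydroxypropan-2-yl)-2,3-dihydrobenzofuran-3-yl acetate | CC(C)(O)[C@@H]1Oc2ccc([C@@H](C)O[Si](C)(C)C(C)(C)C)cc2[C@H]1OC(C)=O | intermediate
13 | (2S,3R)-5-[(1R)-1-(tert-butyldimethylsilyloxy)ethyl]-2-(prop-1-en-2-yl)-2,3-dihydrobenzofuran-3-yl acetate | C=C(C)[C@@H]1Oc2ccc([C@@H](C)O[Si](C)(C)C(C)(C)C)cc2[C@H]1OC(C)=O | intermediate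
14 | (2S,3R)-5-[(1R)-1-(tert-butyldimethylsilyloxy)ethyl]-2-(3-hydroxyprop-1-en-2-yl)-2,3-dihydrobenzofuran-3-yl acetate | C=C(CO)[C@@H]1Oc2ccc([C@@H](C)O[Si](C)(C)C(C)(C)C)cc2[C@H]1OC(C)=O | intermediate
15 | (2S,3R)-5-[(1R)-1-(tert-butyldimethylsilyloxy)ethyl]-2-(3-oxoprop-1-en-2-yl)-2,3-dihydrobenzofuran-3-yl acetate | C=C(C=O)[C@@H]1Oc2ccc([C@@H](C)O[Si](C)(C)C(C)(C)C)cc2[C@H]1OC(C)=O | intermediate
16 | (2S,3R)-5-[(1R)-1-hydroxyethyl]-2-(3-oxoprop-1-en-2-yl)-2,3-dihydrobenzofuran-3-yl acetate | C=C(C=O)[C@@H]1Oc2ccc([C@@H](C)O)cc2[C@H]1OC(C)=O | intermediate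
17 | tiglic acid, (E)-2-methylbut-2-enoic acid | C/C=C(\C)C(=O)O | starting material
18 | (1R)-1-[(2S,3R)-3-acetoxy-2-(3-oxoprop-1-en-2-yl)-2,3-dihydrobenzofuran-5-yl]ethyl (E)-2-methylbut-2-enoate | C=C(C=O)[C@@H]1Oc2ccc([C@@H](C)OC(=O)/C(C)=C/C)cc2[C@H]1OC(C)=O | target

## Step count and risks
Total step count: 13. Longest linear sequence: 11 (steps 1–4 and 7–13).

**1. Step 7.**
- What may go wrong:
  - Attack on a non-chelated conformer of the epoxy aldehyde, which lowers the facial selectivity at C3.
  - Premature opening of the magnesium-activated epoxide by bromide or in the 6-endo mode.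
  - Ionisation at the silyloxy-bearing benzylic carbon para to the phenoxide.
- The fallback sets out from 5 and comes back at 12. It uses only known reaction types and no longer depends on chelation.
- NBS in CH2Cl2 at 0 °C gives the ortho-bromophenol F1.
- n-BuLi (2.2 equiv, THF, −78 °C) deprotonates the phenol and exchanges the bromine to give the O,C-dilithio species F2.
- F2 adds to 8 as aryllithiums do to epoxy aldehydes. After an NH4Cl quench this should give mainly the anti epoxy alcohol F3.
- K2CO3 in MeOH closes F3 in the 5-exo mode to the 2,3-cis diol F4.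
- A Mitsunobu reaction of F4 with AcOH (PPh3, DIAD, THF) inverts C3, with the nucleophile entering from the face away from the C2 substituent, and delivers 12 directly.
- Any syn adduct formed alongside closes to 11 and is acetylated as in step 8, so both C3 epimers converge on 12.

**2. Step 10.**
- What may go wrong:
  - Hydrogen abstraction at C2–H instead of the methyl group.
  - Incomplete or excessive oxidation.
  - Acid-induced loss of acetic acid with aromatisation of the dihydrofuran ring.
- The fallback sets out from 13 and comes back at 15. It replaces C–H oxygenation by C–H chlorination.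
- NCS with catalytic PhSeCl in CH2Cl2 (selenium-catalysed ene-type chlorination) gives the allylic chloride F5.
- N-methylmorpholine N-oxide in MeCN oxidises F5 to the enal, a Kornblum-type oxidation of an activated halide by an amine oxide.

**3. Step 12.**
- What may go wrong:
  - Conjugate addition to, or oligomerisation of, the enal under fluoride.
  - Ionisation of the para-alkoxybenzylic C–O bond, which would erode the C1' configuration.
- The fallback sets out from 13 and comes back at 18. It changes the order of events so that the enal is made last.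
- Buffered n-Bu4NF on 13 gives the isopropenyl alcohol F6.
- Steglich esterification of F6 with 17 gives the isopropenyl tiglate F7.
- SeO2/t-BuOOH should oxidise the isopropenyl group in preference to the electron-poor tiglate alkene and give the allylic alcohol F8.
- MnO2 converts F8 into 18.

## Further compounds
F1 | step 7 | 2-bromo-4-[(1R)-1-(tert-butyldimethylsilyloxy)ethyl]phenol | C[C@@H](O[Si](C)(C)C(C)(C)C)c1ccc(O)c(Br)c1
F2 | step 7 | lithium 4-[(1R)-1-(tert-butyldimethylsilyloxy)ethyl]-2-lithiophenoxide | C[C@@H](O[Si](C)(C)C(C)(C)C)c1ccc(O[Li])c([Li])c1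
F3 | step 7 | 4-[(1R)-1-(tert-butyldimethylsilyloxy)ethyl]-2-{(S)-[(2S)-3,3-dimethyloxiran-2-yl](hydroxy)methyl}phenol (anti epoxy alcohol) | C[C@@H](O[Si](C)(C)C(C)(C)C)c1ccc(O)c(c1)[C@H](O)[C@@H]2OC2(C)C
F4 | step 7 | (2R,3S)-5-[(1R)-1-(tert-butyldimethylsilyloxy)ethyl]-2-(2-hydroxypropan-2-yl)-2,3-dihydrobenzofuran-3-ol (2,3-cis diol) | CC(C)(O)[C@@H]1Oc2ccc([C@@H](C)O[Si](C)(C)C(C)(C)C)cc2[C@@H]1O
F5 | step 10 | (2S,3R)-5-[(1R)-1-(tert-butyldimethylsilyloxy)ethyl]-2-(3-chloroprop-1-en-2-yl)-2,3-dihydrobenzofuran-3-yl acetate | C=C(CCl)[C@@H]1Oc2ccc([C@@H](C)O[Si](C)(C)C(C)(C)C)cc2[C@H]1OC(C)=O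
F6 | step 12 | (2S,3R)-5-[(1R)-1-hydroxyethyl]-2-(prop-1-en-2-yl)-2,3-dihydrobenzofuran-3-yl acetate | C=C(C)[C@@H]1Oc2ccc([C@@H](C)O)cc2[C@H]1OC(C)=O
F7 | step 12 | (1R)-1-[(2S,3R)-3-acetoxy-2-(prop-1-en-2-yl)-2,3-dihydrobenzofuran-5-yl]ethyl (E)-2-methylbut-2-enoate | C=C(C)[C@@H]1Oc2ccc([C@@H](C)OC(=O)/C(C)=C/C)cc2[C@H]1OC(C)=O
F8 | step 12 | (1R)-1-[(2S,3R)-3-acetoxy-2-(3-hydroxyprop-1-en-2-yl)-2,3-dihydrobenzofuran-5-yl]ethyl (E)-2-methylbut-2-enoate | C=C(CO)[C@@H]1Oc2ccc([C@@H](C)OC(=O)/C(C)=C/C)cc2[C@H]1OC(C)=O
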